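The earlier runs and the new flask were computed from invented constants, noise included.

Sunday's run, with 55 mM of initiator, has less substrate left after 120 min than Tuesday's, with 8.9 mM: 13.5 % against 55.8 %.

| setting | Tuesday's | Sunday's | theta | alpha | zeta |
|---|---|---|---|---|---|
| substrate | 0.28 M | 0.28 M | 0.28 M | 0.28 M | 0.28 M |
| gas | 38 mM (held) | 38 mM (held) | 38 mM (held) | 38 mM (held) | 38 mM (held) |
| initiator | 8.9 mM | 55 mM | 12 mM | 75 mM | 30 mM |
| remark | run made earlier | run made earlier |  |  |  |
| time |  |  | 4.0 h | 4.0 h | 4.0 h |

| run | time / min | substrate / % | first chain carrier / % | product / % |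
|---|---|---|---|---|
| Tuesday's | 10.0 | 94.4 | 0 | 4.1 |
| Tuesday's | 30.0 | 85.0 | 0.5 | 14.4 |
| Tuesday's | 60.0 | 73.8 | 0 | 26.3 |
| Tuesday's | 80.0 | 66.8 | 0 | 31.8 |
| Tuesday's | 120 | 55.8 | 0.8 | 41.9 |
| Sunday's | 10.0 | 86.7 | 0.6 | 13.2 |
| Sunday's | 20.0 | 71.9 | 0 | 26.5 |
| Sunday's | 30.0 | 61.6 | 0.4 | 37.4 |
| Sunday's | 60.0 | 37.6 | 0.2 | 61.4 |
| Sunday's | 120 | 13.5 | 0.1 | 85.3 |

(each reading ± 0.5 percentage points)

- at the start none of the gas is in solution

1. which of these there is most of at the end, counted by the substrate in it, theta (substrate / first chain carrier / product)
2. which of these there is most of at the end, counted by the substrate in it, alpha (substrate / first chain carrier / product)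
3. which of these there is most of at the end, counted by the substrate in it, zeta (substrate / first chain carrier / product)
4. how much there is at the end of the one of these that leads, in percent of the substrate charged: theta
5. how much there is at the end of the one of these that leads, in percent of the substrate charged: alpha
6. how much there is at the end of the one of these that leads, in percent of the substrate charged: zeta

Those readings are 0.842 substrate half-lives for Tuesday's run and 2.89 for Sunday's, so the pace goes as [initiator] to the power 0.677. If you scale Tuesday's count by that power and by the time, theta gets 2.06. This is the half-life count, the number of substrate half-lives that fit into the time, taking the decay as steady and pseudo-first-order. Zeta gets 3.83 and alpha 7.13.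

Each count exceeds 1, and halving that many times leaves 24.0 % of the substrate in theta, 7.02 % in zeta and 0.715 % in alpha. Tuesday's last readings leave 2.30 % unaccounted for, so I reckon product at 73.7 %, 90.7 % and 97.0 %, leading in each flask.

Was one number enough? The count assumes a steady pace, yet the readings stop at 120 min, before 4.0 h. Tuesday's run gave 0.438 half-lives in its first 60.0 min and 0.403 in the next, while Sunday's gave 1.41, then 1.48. So I take theta's 73.7 % as an estimate more likely high than low.

The forecast also names product in each flask, with 68 % for theta, 91 % for zeta and 97.5 % for alpha. Its theta stands lower than my figure, on the grounds that “the chain slowly weakens at low initiator”.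

The flasks give product in each: 66.5 % in theta, 87.1 % in zeta and 97.2 % in alpha, and the forecast is right on each, within its margin.

    2 second chain carrier → ended chains (k = 4.00 × 10⁷ /M/s)
    gas ⇌ partner, rate k2*(csat - [partner]) (kL = 19.3 /h)
    first chain carrier → ended carrier (k = 29900 /h)
    partner + first chain carrier → product + second chain carrier (k = 12000 /M/s)
    initiator → 2 initiating radical (k = 0.433 /h)
    substrate + second chain carrier → by-product + first chain carrier (k = 2.23 × 10⁶ /M/h)
    substrate + initiating radical → capped initiator + first chain carrier (k = 1.52 × 10⁷ /M/h)

Alpha's product has moved by 6 points at 36.9 mM of initiator, the nearest such amount below its 75 mM. Theta kept 32 % of its substrate, which is 1.64 half-lives against the count's 2.06. Read theta at 1.0 h and the count scales to 0.515, which leaves 70.0 % of the substrate; theta then holds 69.2 %.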